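**Retrosynthetic overview**

- Numbering: ring C1 (quaternary, carries the allyl group and the side chain), C2H2, C3(OMe), C4=C5, C6(=O); side chain C8(H)(CH3)–C7(H)(OH)Ar. The strategy rests on the C3 carbinol carbon of the cyclohexenone ring, which is allylic to the cis C4=C5 bond that is conjugated to the C6 ketone: the C3–C4 bond is cut to a C3 aldehyde and a (Z)-β-iodoenone (C4–I).
- Endgame: target ⇐ removal of the C7 silyl ether ⇐ O-methylation at C3 (MeI, Ag2O) ⇐ intramolecular Nozaki–Hiyama–Kishi closure, which forms C3–C4, the cyclohexenone ring (formed last) and the C3 stereocentre.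
- Open-chain precursor ⇐ prenyl group as the masked C2–C3 aldehyde (epoxidation, then periodic acid, so that the allyl group survives) and ynone as the masked iodoenone (NaI, AcOH); ynone ⇐ Weinreb amide ⇐ opening of a γ-lactone that holds the quaternary C1.
- Lactone ⇐ cis-lactone by prenylation, then allylation anti to the C8 methyl and C7 aryl (sets C1); cis-lactone ⇐ syn crotylboration of 3,4-dimethoxybenzaldehyde (sets C7 and C8), hydroboration, oxidative lactonisation. The lactone is a temporary ring, formed first and opened before the carbocycle is closed.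

Key step: step 12

Assumption: the (Z)-crotylborane made from (−)-Ipc2BOMe (the reagent derived from (+)-α-pinene) is taken to attack the Si face of aldehyde 1, as it does with benzaldehyde.

**Route**

Step 1
Reactants: 1 3,4-dimethoxybenzaldehyde; 2 cis-2-butene
Product: 6 (1S,2R)-1-(3,4-dimethoxyphenyl)-2-methylbut-3-en-1-ol, via (Z)-crotylpotassium 3 (not isolated), via (Z)-crotyldiisopinocampheylborane 4 (not isolated), via borinate ester 5 (not isolated)
Conditions: 2, KOtBu, n-BuLi, THF, −78 → −45 °C; (−)-Ipc2BOMe, −78 °C; BF3·OEt2; 1, −78 °C; then NaOH, H2O2, rt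
Reagents that add atoms: cis-2-butene 2, C/C=C\C
Why: Brown crotylboration through a closed chair (Zimmerman–Traxler) transition state, in which the Z geometry of the crotyl group gives the syn C7/C8 relationship and the isopinocampheyl groups direct the attack to the Si face of the aldehyde, so that C7 should be S and C8 R.

Step 2
Reactants: 6 (1S,2R)-1-(3,4-dimethoxyphenyl)-2-methylbut-3-en-1-ol
Product: 8 (1S,2R)-1-(3,4-dimethoxyphenyl)-2-methylbutane-1,4-diol, via B-alkyl-9-BBN adduct 7 (not isolated)
Conditions: 9-BBN, THF, 0 °C → rt; then NaOH, H2O2, 0 °C → rt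
Reagents that add atoms: hydrogen peroxide, OO
Why: anti-Markovnikov hydroboration–oxidation of the terminal alkene, in which 9-BBN places boron on the terminal carbon and C7 and C8 are not touched.

Step 3
Reactants: 8 (1S,2R)-1-(3,4-dimethoxyphenyl)-2-methylbutane-1,4-diol
Product: 10 (4R,5S)-5-(3,4-dimethoxyphenyl)-4-methyloxolan-2-one (cis-lactone), via lactol 9 (not isolated)
Conditions: TEMPO (cat.), PhI(OAc)2, CH2Cl2, rt
Reagents that add atoms: none
Why: oxidative lactonisation of a 1,4-diol, in which the oxoammonium oxidant takes the primary alcohol first, the C7 hydroxyl traps the aldehyde as lactol 9 and this is oxidised on to the lactone without change at C7 or C8.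

Step 4
Reactants: 10 (4R,5S)-5-(3,4-dimethoxyphenyl)-4-methyloxolan-2-one; 11 prenyl bromide
Product: 13 (3R,4R,5S)-5-(3,4-dimethoxyphenyl)-4-methyl-3-(3-methylbut-2-enyl)oxolan-2-one, via lithium enolate 12 (not isolated)
Conditions: LiN(iPr)2, THF, −78 °C; 11, −78 → −40 °C
Reagents that add atoms: prenyl bromide 11, CC(C)=CCBr
Why: lactone enolate alkylation with a reactive allylic bromide; the electrophile should enter anti to the C8 methyl, but the configuration of this carbon is erased when the next enolate is formed.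

Step 5
Reactants: 13 (3R,4R,5S)-5-(3,4-dimethoxyphenyl)-4-methyl-3-(3-methylbut-2-enyl)oxolan-2-one; 14 allyl bromide
Product: 16 (3S,4R,5S)-3-allyl-5-(3,4-dimethoxyphenyl)-4-methyl-3-(3-methylbut-2-enyl)oxolan-2-one, via lithium enolate 15 (not isolated)
Conditions: LiN(iPr)2, THF/DMPU, −78 °C; 14, −78 → −20 °C
Reagents that add atoms: allyl bromide 14, C=CCBr
Why: alkylation of a tetrasubstituted lactone enolate; methyl and aryl lie on the same face of the cis-lactone, so allyl bromide should attack the open face and end trans to the C8 methyl, which sets the quaternary C1 as required and is the reason for bringing in prenyl first and allyl second.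

Step 6
Reactants: 16 (3S,4R,5S)-3-allyl-5-(3,4-dimethoxyphenyl)-4-methyl-3-(3-methylbut-2-enyl)oxolan-2-one
Product: 17 (2S,3R,4S)-2-allyl-4-(3,4-dimethoxyphenyl)-4-hydroxy-N-methoxy-N,3-dimethyl-2-(3-methylbut-2-enyl)butanamide
Conditions: MeNH(OMe)·HCl, AlMe3, CH2Cl2, 0 °C → reflux; aq. potassium sodium tartrate, 0 °C; crude used at once
Reagents that add atoms: N,O-dimethylhydroxylamine hydrochloride, CNOC.Cl
Why: Weinreb aminolysis of a lactone with the aluminium amide made in the flask; the aluminium alkoxide keeps the ring open until work-up and no stereocentre takes part.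

Step 7
Reactants: 17 (2S,3R,4S)-2-allyl-4-(3,4-dimethoxyphenyl)-4-hydroxy-N-methoxy-N,3-dimethyl-2-(3-methylbut-2-enyl)butanamide
Product: 18 (2S,3R,4S)-2-allyl-4-(tert-butyldimethylsilyloxy)-4-(3,4-dimethoxyphenyl)-N-methoxy-N,3-dimethyl-2-(3-methylbut-2-enyl)butanamide
Conditions: 2,6-lutidine, TBSOTf, CH2Cl2, −78 → 0 °C
Reagents that add atoms: tert-butyldimethylsilyl trifluoromethanesulfonate, CC(C)(C)[Si](C)(C)OS(=O)(=O)C(F)(F)F
Why: silylation of a hindered secondary alcohol with a silyl triflate should outrun relactonisation, and a silyl ether is chosen for C7 because fluoride removes it at the end without the acid that would ionise the electron-rich benzylic C7–O bond.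

Step 8
Reactants: 18 (2S,3R,4S)-2-allyl-4-(tert-butyldimethylsilyloxy)-4-(3,4-dimethoxyphenyl)-N-methoxy-N,3-dimethyl-2-(3-methylbut-2-enyl)butanamide; 19 ethynylmagnesium bromide
Product: 21 (4S,5R,6S)-4-allyl-6-(tert-butyldimethylsilyloxy)-6-(3,4-dimethoxyphenyl)-5-methyl-4-(3-methylbut-2-enyl)hex-1-yn-3-one, via tetrahedral magnesium chelate 20 (not isolated)
Conditions: 19 (excess), THF, 0 °C → rt; poured into cold aq. NaHSO4
Reagents that add atoms: ethynylmagnesium bromide 19, C#C[Mg]Br
Why: Weinreb ketone synthesis, in which the chelated tetrahedral adduct 20 lasts until the quench so that only one ethynyl group adds, and the inverse acidic quench keeps the released amine from adding to the ynone.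

Step 9
Reactants: 21 (4S,5R,6S)-4-allyl-6-(tert-butyldimethylsilyloxy)-6-(3,4-dimethoxyphenyl)-5-methyl-4-(3-methylbut-2-enyl)hex-1-yn-3-one
Product: 22 (1Z,4S,5R,6S)-4-allyl-6-(tert-butyldimethylsilyloxy)-6-(3,4-dimethoxyphenyl)-1-iodo-5-methyl-4-(3-methylbut-2-enyl)hex-1-en-3-one
Conditions: NaI, AcOH, rt, dark
Reagents that add atoms: sodium iodide, [Na+].[I-]
Why: conjugate hydroiodination of an ynone, in which iodide adds to C4 and the allenol is protonated anti to iodine to give the kinetic Z alkene, while the isolated alkenes and the silyl ether should not react in this weakly acidic medium.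

Step 10
Reactants: 22 (1Z,4S,5R,6S)-4-allyl-6-(tert-butyldimethylsilyloxy)-6-(3,4-dimethoxyphenyl)-1-iodo-5-methyl-4-(3-methylbut-2-enyl)hex-1-en-3-one
Product: 23 (1Z,4S,5R,6S)-4-allyl-6-(tert-butyldimethylsilyloxy)-6-(3,4-dimethoxyphenyl)-4-[(3,3-dimethyloxiran-2-yl)methyl]-1-iodo-5-methylhex-1-en-3-one (both epoxide epimers)
Conditions: mCPBA (1.05 equiv), NaHCO3, CH2Cl2, 0 °C
Reagents that add atoms: 3-chloroperoxybenzoic acid, OOC(=O)c1cccc(Cl)c1
Why: Prilezhaev epoxidation, in which the trisubstituted prenyl alkene is far more nucleophilic than the monosubstituted allyl alkene or the electron-poor iodoenone, and the configuration of the new epoxide carbon does not matter because that carbon becomes the aldehyde.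

Step 11
Reactants: 23 (1Z,4S,5R,6S)-4-allyl-6-(tert-butyldimethylsilyloxy)-6-(3,4-dimethoxyphenyl)-4-[(3,3-dimethyloxiran-2-yl)methyl]-1-iodo-5-methylhex-1-en-3-one
Product: 25 (3S,5Z)-3-allyl-3-[(1S,2R)-1-(tert-butyldimethylsilyloxy)-1-(3,4-dimethoxyphenyl)propan-2-yl]-6-iodo-4-oxohex-5-enal, via vicinal diol 24 (not isolated)
Conditions: H5IO6, THF/Et2O, 0 °C
Reagents that add atoms: none
Why: periodic acid opens the epoxide to diol 24 and cleaves it (Malaprade glycol cleavage) to the C3 aldehyde and acetone; these two selective steps take the place of an ozonolysis, which would not reliably spare the allyl group and the dimethoxyarene.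

Step 12
Reactants: 25 (3S,5Z)-3-allyl-3-[(1S,2R)-1-(tert-butyldimethylsilyloxy)-1-(3,4-dimethoxyphenyl)propan-2-yl]-6-iodo-4-oxohex-5-enal
Product: 27 (4S,6S)-6-allyl-6-[(1S,2R)-1-(tert-butyldimethylsilyloxy)-1-(3,4-dimethoxyphenyl)propan-2-yl]-4-hydroxycyclohex-2-en-1-one, via alkenylchromium dichloride 26 (not isolated)
Conditions: CrCl2 (excess), NiCl2 (cat.), degassed DMSO/THF, rt, high dilution, slow addition of 25
Reagents that add atoms: none
Why: divalent chromium reduces NiCl2 to zerovalent nickel, which inserts into the C4–I bond with retention of the Z geometry, and transmetalation to trivalent chromium gives the alkenylchromium 26, which adds to the C3 aldehyde (intramolecular Nozaki–Hiyama–Kishi reaction). The closest known reaction type is the cyclisation of alkenyl iodides, (Z)-β-iodoenones and (Z)-β-iodoacrylates among them, onto tethered aldehydes to give cyclic allylic alcohols. The cyclohexenone ring closes in the 6-exo-trig mode, with the aldehyde C=O outside the new ring, and the Z alkene becomes the ring cis C4=C5 bond. The new stereocentre C3 is controlled by the quaternary C1: in the half-chair transition state the branched C8 side chain should lie pseudo-equatorial and the allyl group pseudo-axial, and the chromium-bound aldehyde oxygen takes the pseudo-equatorial position to avoid the 1,3-diaxial contact with the allyl group, which places the C3 oxygen cis to the side chain (C3 S). The step needs chemoselectivity for the aldehyde over the C6 ketone and the two alkenes, which the aldehyde preference and low basicity of organochromium reagents secure, and it needs ring closure to beat intermolecular coupling, which the six-membered transition state and the dilution secure.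

Step 13
Reactants: 27 (4S,6S)-6-allyl-6-[(1S,2R)-1-(tert-butyldimethylsilyloxy)-1-(3,4-dimethoxyphenyl)propan-2-yl]-4-hydroxycyclohex-2-en-1-one
Product: 28 (4S,6S)-6-allyl-6-[(1S,2R)-1-(tert-butyldimethylsilyloxy)-1-(3,4-dimethoxyphenyl)propan-2-yl]-4-methoxycyclohex-2-en-1-one
Conditions: MeI, Ag2O, 4 Å MS, MeCN, rt → 40 °C, dark
Reagents that add atoms: iodomethane, CI
Why: Purdie methylation, in which Ag2O activates MeI without forming a free alkoxide, so the γ-hydroxy enone should not be deprotonated at C3 and isomerise to the 1,4-dione, and C3 keeps its configuration because its C–O bond is not broken.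

Step 14
Reactants: 28 (4S,6S)-6-allyl-6-[(1S,2R)-1-(tert-butyldimethylsilyloxy)-1-(3,4-dimethoxyphenyl)propan-2-yl]-4-methoxycyclohex-2-en-1-one
Product: 29 (4S,6S)-6-allyl-6-[(1S,2R)-1-(3,4-dimethoxyphenyl)-1-hydroxypropan-2-yl]-4-methoxycyclohex-2-en-1-one (target)
Conditions: HF·pyridine, pyridine, THF, 0 °C → rt
Reagents that add atoms: none
Why: fluoride cleavage of the silyl ether under buffered conditions, which should leave the allylic methyl ether, the enone and the benzylic C7–O bond (and so C7) intact.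

**Compound list**

1 | 3,4-dimethoxybenzaldehyde | COc1ccc(C=O)cc1OC | starting material
2 | cis-2-butene | C/C=C\C | starting material
3 | (Z)-crotylpotassium | C/C=C\C[K] | intermediate (not isolated)
4 | (Z)-crotyldiisopinocampheylborane, isopinocampheyl groups from (+)-α-pinene | C/C=C\CB([C@@H]1C[C@@H]2C[C@@H](C2(C)C)[C@H]1C)[C@@H]1C[C@@H]2C[C@@H](C2(C)C)[C@H]1C | intermediate (not isolated)
5 | diisopinocampheylborinate ester of 6 | C=C[C@@H](C)[C@H](OB([C@@H]1C[C@@H]2C[C@@H](C2(C)C)[C@H]1C)[C@@H]1C[C@@H]2C[C@@H](C2(C)C)[C@H]1C)c1ccc(OC)c(OC)c1 | intermediate (not isolated)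
6 | (1S,2R)-1-(3,4-dimethoxyphenyl)-2-methylbut-3-en-1-ol (syn) | C=C[C@@H](C)[C@H](O)c1ccc(OC)c(OC)c1 | intermediate
7 | B-alkyl-9-BBN adduct of 6 (boron on the terminal carbon) | C1CCC2CCCC1B2CC[C@@H](C)[C@H](O)c1ccc(OC)c(OC)c1 | intermediate (not isolated)
8 | (1S,2R)-1-(3,4-dimethoxyphenyl)-2-methylbutane-1,4-diol | OCC[C@@H](C)[C@H](O)c1ccc(OC)c(OC)c1 | intermediate
9 | (4R,5S)-5-(3,4-dimethoxyphenyl)-4-methyloxolan-2-ol (lactol, both anomers) | OC1C[C@@H](C)[C@H](O1)c2ccc(OC)c(OC)c2 | intermediate (not isolated)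
10 | (4R,5S)-5-(3,4-dimethoxyphenyl)-4-methyloxolan-2-one (cis-lactone) | O=C1C[C@@H](C)[C@H](O1)c2ccc(OC)c(OC)c2 | intermediate
11 | prenyl bromide (1-bromo-3-methylbut-2-ene) | CC(C)=CCBr | starting material
12 | lithium enolate of 10 | [Li]OC1=C[C@@H](C)[C@H](O1)c2ccc(OC)c(OC)c2 | intermediate (not isolated)
13 | (3R,4R,5S)-5-(3,4-dimethoxyphenyl)-4-methyl-3-(3-methylbut-2-enyl)oxolan-2-one (prenyl trans to methyl) | O=C1[C@H](CC=C(C)C)[C@@H](C)[C@H](O1)c2ccc(OC)c(OC)c2 | intermediate
14 | allyl bromide | C=CCBr | starting material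
15 | lithium enolate of 13 | [Li]OC1=C(CC=C(C)C)[C@@H](C)[C@H](O1)c2ccc(OC)c(OC)c2 | intermediate (not isolated)
16 | (3S,4R,5S)-3-allyl-5-(3,4-dimethoxyphenyl)-4-methyl-3-(3-methylbut-2-enyl)oxolan-2-one (allyl trans to methyl and aryl) | O=C1[C@@](CC=C)(CC=C(C)C)[C@@H](C)[C@H](O1)c2ccc(OC)c(OC)c2 | intermediate
17 | (2S,3R,4S)-2-allyl-4-(3,4-dimethoxyphenyl)-4-hydroxy-N-methoxy-N,3-dimethyl-2-(3-methylbut-2-enyl)butanamide | C=CC[C@@](C(=O)N(C)OC)([C@@H](C)[C@H](O)c1ccc(OC)c(OC)c1)CC=C(C)C | intermediate
18 | (2S,3R,4S)-2-allyl-4-(tert-butyldimethylsilyloxy)-4-(3,4-dimethoxyphenyl)-N-methoxy-N,3-dimethyl-2-(3-methylbut-2-enyl)butanamide | C=CC[C@@](C(=O)N(C)OC)([C@@H](C)[C@H](O[Si](C)(C)C(C)(C)C)c1ccc(OC)c(OC)c1)CC=C(C)C | intermediate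
19 | ethynylmagnesium bromide | C#C[Mg]Br | starting material
20 | tetrahedral magnesium chelate from 18 and 19 (bromomagnesium alkoxide of the N-methoxy-N-methyl hemiaminal) | C=CC[C@@](C(O[Mg]Br)(C#C)N(C)OC)([C@@H](C)[C@H](O[Si](C)(C)C(C)(C)C)c1ccc(OC)c(OC)c1)CC=C(C)C | intermediate (not isolated)
21 | (4S,5R,6S)-4-allyl-6-(tert-butyldimethylsilyloxy)-6-(3,4-dimethoxyphenyl)-5-methyl-4-(3-methylbut-2-enyl)hex-1-yn-3-one | C=CC[C@@](C(=O)C#C)([C@@H](C)[C@H](O[Si](C)(C)C(C)(C)C)c1ccc(OC)c(OC)c1)CC=C(C)C | intermediate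
22 | (1Z,4S,5R,6S)-4-allyl-6-(tert-butyldimethylsilyloxy)-6-(3,4-dimethoxyphenyl)-1-iodo-5-methyl-4-(3-methylbut-2-enyl)hex-1-en-3-one | C=CC[C@@](C(=O)/C=C\I)([C@@H](C)[C@H](O[Si](C)(C)C(C)(C)C)c1ccc(OC)c(OC)c1)CC=C(C)C | intermediate
23 | epoxide of 22 at the prenyl alkene (both epoxide epimers) | C=CC[C@@](C(=O)/C=C\I)([C@@H](C)[C@H](O[Si](C)(C)C(C)(C)C)c1ccc(OC)c(OC)c1)CC1OC1(C)C | intermediate
24 | vicinal diol from 23 (2,3-dihydroxy-3-methylbutyl group on C1, both carbinol epimers) | C=CC[C@@](C(=O)/C=C\I)([C@@H](C)[C@H](O[Si](C)(C)C(C)(C)C)c1ccc(OC)c(OC)c1)CC(O)C(C)(C)O | intermediate (not isolated)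
25 | (3S,5Z)-3-allyl-3-[(1S,2R)-1-(tert-butyldimethylsilyloxy)-1-(3,4-dimethoxyphenyl)propan-2-yl]-6-iodo-4-oxohex-5-enal (key-step precursor) | C=CC[C@@](C(=O)/C=C\I)([C@@H](C)[C@H](O[Si](C)(C)C(C)(C)C)c1ccc(OC)c(OC)c1)CC=O | intermediate
26 | (Z)-alkenylchromium dichloride from 25 (trivalent chromium on C4) | C=CC[C@@](C(=O)/C=C\[Cr](Cl)Cl)([C@@H](C)[C@H](O[Si](C)(C)C(C)(C)C)c1ccc(OC)c(OC)c1)CC=O | intermediate (not isolated)
27 | (4S,6S)-6-allyl-6-[(1S,2R)-1-(tert-butyldimethylsilyloxy)-1-(3,4-dimethoxyphenyl)propan-2-yl]-4-hydroxycyclohex-2-en-1-one (key-step product) | C=CC[C@@]1([C@@H](C)[C@H](O[Si](C)(C)C(C)(C)C)c2ccc(OC)c(OC)c2)C[C@H](O)C=CC1=O | intermediate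
28 | (4S,6S)-6-allyl-6-[(1S,2R)-1-(tert-butyldimethylsilyloxy)-1-(3,4-dimethoxyphenyl)propan-2-yl]-4-methoxycyclohex-2-en-1-one | C=CC[C@@]1([C@@H](C)[C@H](O[Si](C)(C)C(C)(C)C)c2ccc(OC)c(OC)c2)C[C@H](OC)C=CC1=O | intermediate
29 | (4S,6S)-6-allyl-6-[(1S,2R)-1-(3,4-dimethoxyphenyl)-1-hydroxypropan-2-yl]-4-methoxycyclohex-2-en-1-one | C=CC[C@@]1([C@@H](C)[C@H](O)c2ccc(OC)c(OC)c2)C[C@H](OC)C=CC1=O | target

**Step count and risks**

Total step count: 14. Longest linear sequence: 14 steps (1 → 29).

Steps most likely to fail: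

1. Step 12. What may go wrong: attack of the alkenylchromium on both faces of the C3 aldehyde, because the pseudo-equatorial preference of the C8 side chain over the allyl group at C1 is modest; reductive loss of iodine before ring closure may also compete. The fallback sets out from 25: the cyclisation is run as in step 12 and the C3 epimers are separated. The unwanted (4R,6S)-alcohol F1 is inverted by a Mitsunobu reaction (4-nitrobenzoic acid, PPh3, diisopropyl azodicarboxylate, THF, 0 °C) to the 4-nitrobenzoate F2, which has the C3 configuration of 27. Methanolysis (K2CO3, MeOH, 0 °C) then gives 27, where the route is rejoined. C3 is then set by an SN2 inversion and no longer by the transition state of the ring closure.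

2. Step 6 (with the silylation of step 7, which must follow at once). What may go wrong: slow attack of the aluminium amide on the carbonyl next to the quaternary C1, ionisation of the electron-rich benzylic C7–O bond by the Lewis acid with epimerisation at C7, and closure of 17 back to 16 before the hydroxyl is silylated. The fallback sets out from 16 and never passes through an open hydroxy amide. Reduction with LiAlH4 (THF, 0 °C) gives the (2S,3R,4S)-butane-1,4-diol F3, and TBSOTf with 2,6-lutidine silylates both hydroxyls to the bis(silyl ether) F4. HF·pyridine buffered with pyridine (THF, 0 °C) removes the primary silyl ether to give the primary alcohol F5, and Dess–Martin periodinane oxidises it to the aldehyde F6. Addition of 19 (THF, 0 °C) gives the propargylic alcohol F7 as both carbinol epimers, and a second Dess–Martin oxidation gives the ynone 21, where the route is rejoined. This path would also answer a sluggish addition in step 8.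

3. Step 11 (with the epoxidation of step 10). What may go wrong: loss of the C7 silyl ether or Z to E isomerisation of the iodoenone in the acidic periodic acid medium, or oxidation at iodine or at the allyl group by the peracid. The fallback sets out from 22. Osmium-catalysed dihydroxylation of the prenyl alkene (OsO4 cat., (DHQD)2PHAL, 4-methylmorpholine N-oxide, acetone/H2O, 0 °C; the ligand-accelerated osmylation prefers the trisubstituted alkene) gives the diol 24, this time isolated. NaIO4 on silica gel in CH2Cl2 at rt then cleaves it to 25, where the route is rejoined. No acid and no peracid are used, and no compound outside the list is made (F0).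

**Further compounds**

F1 | step 12 | (4R,6S)-6-allyl-6-[(1S,2R)-1-(tert-butyldimethylsilyloxy)-1-(3,4-dimethoxyphenyl)propan-2-yl]-4-hydroxycyclohex-2-en-1-one (C3 epimer of 27) | C=CC[C@@]1([C@@H](C)[C@H](O[Si](C)(C)C(C)(C)C)c2ccc(OC)c(OC)c2)C[C@@H](O)C=CC1=O
F2 | step 12 | 4-nitrobenzoate of 27 (C3 configuration as in 27) | C=CC[C@@]1([C@@H](C)[C@H](O[Si](C)(C)C(C)(C)C)c2ccc(OC)c(OC)c2)C[C@H](OC(=O)c3ccc(cc3)[N+](=O)[O-])C=CC1=O
F3 | step 6 | (2S,3R,4S)-2-allyl-4-(3,4-dimethoxyphenyl)-3-methyl-2-(3-methylbut-2-enyl)butane-1,4-diol | C=CC[C@@](CO)([C@@H](C)[C@H](O)c1ccc(OC)c(OC)c1)CC=C(C)C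
F4 | step 6 | bis(tert-butyldimethylsilyl) ether of F3 | C=CC[C@@](CO[Si](C)(C)C(C)(C)C)([C@@H](C)[C@H](O[Si](C)(C)C(C)(C)C)c1ccc(OC)c(OC)c1)CC=C(C)C
F5 | step 6 | (2S,3R,4S)-2-allyl-4-(tert-butyldimethylsilyloxy)-4-(3,4-dimethoxyphenyl)-3-methyl-2-(3-methylbut-2-enyl)butan-1-ol | C=CC[C@@](CO)([C@@H](C)[C@H](O[Si](C)(C)C(C)(C)C)c1ccc(OC)c(OC)c1)CC=C(C)C
F6 | step 6 | (2S,3R,4S)-2-allyl-4-(tert-butyldimethylsilyloxy)-4-(3,4-dimethoxyphenyl)-3-methyl-2-(3-methylbut-2-enyl)butanal | C=CC[C@@](C=O)([C@@H](C)[C@H](O[Si](C)(C)C(C)(C)C)c1ccc(OC)c(OC)c1)CC=C(C)C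
F7 | step 6 | (4S,5R,6S)-4-allyl-6-(tert-butyldimethylsilyloxy)-6-(3,4-dimethoxyphenyl)-5-methyl-4-(3-methylbut-2-enyl)hex-1-yn-3-ol (both C3 carbinol epimers) | C=CC[C@@](C(O)C#C)([C@@H](C)[C@H](O[Si](C)(C)C(C)(C)C)c1ccc(OC)c(OC)c1)CC=C(C)C
F0 | step 11 | none | none
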